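**Retrosynthetic overview**

1. The target is (4S)-4-hydroxy-2-octadecanoylcyclohexane-1,3-dione; ring atoms are C1 and C3 (carbonyls; C1 carries the enolic OH in the drawn tautomer), C2 (acyl-bearing), C4 (carbinol), C5 and C6 (methylenes). Its single ring is closed in step 2.
2. Key disconnection: C5–C6 and C1–C2 together, giving an (S)-epoxy β-diketone (C2–C3–C4–C5 plus the side chain) and a malonate that supplies C6 and C1. This mirrors the malonyl extension and Claisen cyclisation by which polyketide synthases are presumed to build 2-acylcyclohexane-1,3-diones.
3. Enabling feature: the C4 carbinol and its neighbour C5H2 are a latent terminal epoxide (C5 electrophilic, C4–O stereocenter already in place); C2, between the C3 and side-chain carbonyls, is a doubly activated carbanion; C1/C6 is an acetate unit reachable from malonate, so the six-membered ring closes by C2 attacking C1.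
4. The epoxy diketone comes from a crossed Claisen condensation of nonadecan-2-one with methyl (S)-glycidate (C2–C3 bond); the glycidate is the source of the only stereocenter.
5. The extra malonate ester on C6, which activates the key step, is removed last by acidolysis and decarboxylation.

Key step: step 2

Remark: the β-di- and β-triketones are drawn as one tautomer each although they exist as enol mixtures, and the ester-bearing ring carbon of the annulation product is carried as an epimer mixture because it is removed in step 3.

**Step 1**
Reactants: 1 nonadecan-2-one; 2 methyl (S)-glycidate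
Product: 4 (S)-1-(oxiran-2-yl)icosane-1,3-dione, via lithium enolate 3 (not isolated)
Conditions: LiN(SiMe3)2 (2.2 equiv), THF, −78 °C; then 2, −78 → −30 °C; AcOH quench at −78 °C; product used promptly
Reagents that add atoms: none
Why: Crossed Claisen condensation: the kinetic lithium enolate 3, formed at the methyl group of 1, should acylate at the α-oxygen-activated ester carbonyl of 2 much faster than it opens the oxirane at low temperature, the second equivalent of base stores the product as its chelated lithium diketonate until the quench, and the oxirane stereocenter of 2 is carried over unchanged because none of its bonds is touched.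

**Step 2**
Reactants: 4 (S)-1-(oxiran-2-yl)icosane-1,3-dione; 5 tert-butyl methyl malonate
Product: 8 tert-butyl (5S)-5-hydroxy-3-octadecanoyl-2,4-dioxocyclohexane-1-carboxylate, via hydroxy malonate 6 (not isolated), via lactone 7 (not isolated)
Conditions: NaOMe (2.2 equiv), MeOH–THF (1:1), 0 °C → 60 °C; then cold 1 M HCl to pH 3
Reagents that add atoms: none
Why: Proposed new method: a malonate epoxide-opening/Claisen annulation in which 4 is first held as its sodium diketonate, sodiomalonate from 5 opens the oxirane at its CH2 terminus by SN2 attack (forming C5–C6 and giving 6, with the C4–O bond and its S configuration untouched), the liberated alkoxide closes on the methyl ester to lactone 7, and the diketonate carbon C2 then acylates itself with the lactone carbonyl (or, after reversible methanolysis, with the methyl ester of 6), forming C1–C2 and setting the C4 hydroxyl free. The closest known reaction types are the Michael–Claisen annulation of malonates with enones that gives cyclohexane-1,3-diones, the lactone synthesis from epoxides and sodiomalonates, and the Lacey–Dieckmann-type closure of 5,7-dioxo esters to 2-acylcyclohexane-1,3-diones; only their union on an epoxide in one flask is new. The transient lactone closes 5-exo-trig and the carbocycle closes 6-exo-trig by attack of the diketonate carbon, and the sequence should be pulled forward because the product is trapped as the strongly stabilised β-triketonate. The only new stereocenter, C6 with its tert-butyl ester, is not controlled and needs no control since step 3 erases it, while C4 should stay intact because the neighbouring C3 carbonyl is part of the diketonate and later triketonate anion and so is not enolised toward C4. The step needs attack at the oxirane CH2 (secured by the unsubstituted terminus), acylation through the methyl-ester-derived carbonyl and not the tert-butyl ester (secured by the bulk of the latter), and C- not O-reactivity of the diketonate (secured by sodium chelation, which turns both oxygens away from the oxirane, and by the reversibility of O-acylation).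

**Step 3**
Reactants: 8 tert-butyl (5S)-5-hydroxy-3-octadecanoyl-2,4-dioxocyclohexane-1-carboxylate
Product: 10 (S)-4-hydroxy-2-octadecanoylcyclohexane-1,3-dione, via keto acid 9 (not isolated)
Conditions: CF3CO2H–CH2Cl2 (1:3), 0 °C → rt; evaporate; toluene, 60 °C
Reagents that add atoms: none
Why: Acidolysis of the tert-butyl ester (loss of 2-methylpropene) gives the β-keto acid 9, which should lose CO2 through the usual six-membered transition state on gentle warming (β-keto ester cleavage–decarboxylation), while the C4 carbinol, α to a carbonyl and therefore not prone to ionisation, keeps its S configuration and no new stereocenter is formed.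

**Compound list**

1 | nonadecan-2-one | CCCCCCCCCCCCCCCCCC(C)=O | starting material
2 | methyl (S)-glycidate, methyl (2S)-oxirane-2-carboxylate | COC(=O)[C@@H]1CO1 | starting material
3 | lithium nonadec-1-en-2-olate | CCCCCCCCCCCCCCCCCC(=C)[O-].[Li+] | intermediate
4 | (S)-1-(oxiran-2-yl)icosane-1,3-dione | CCCCCCCCCCCCCCCCCC(=O)CC(=O)[C@@H]1CO1 | intermediate
5 | tert-butyl methyl malonate | COC(=O)CC(=O)OC(C)(C)C | starting material
6 | 1-tert-butyl 3-methyl 2-[(2S)-2-hydroxy-3,5-dioxodocosyl]propanedioate (epimer mixture at the malonate carbon) | CCCCCCCCCCCCCCCCCC(=O)CC(=O)[C@@H](O)CC(C(=O)OC)C(=O)OC(C)(C)C | intermediate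
7 | tert-butyl (5S)-2-oxo-5-(3-oxoicosanoyl)oxolane-3-carboxylate (epimer mixture at C3) | CCCCCCCCCCCCCCCCCC(=O)CC(=O)[C@@H]1CC(C(=O)OC(C)(C)C)C(=O)O1 | intermediate
8 | tert-butyl (5S)-5-hydroxy-3-octadecanoyl-2,4-dioxocyclohexane-1-carboxylate (epimer mixture at C1, drawn as an enol) | CCCCCCCCCCCCCCCCCC(=O)C1=C(O)C(C(=O)OC(C)(C)C)C[C@H](O)C1=O | intermediate
9 | (5S)-5-hydroxy-3-octadecanoyl-2,4-dioxocyclohexane-1-carboxylic acid (epimer mixture at C1, drawn as an enol) | CCCCCCCCCCCCCCCCCC(=O)C1=C(O)C(C(=O)O)C[C@H](O)C1=O | intermediate
10 | (S)-4-hydroxy-2-octadecanoylcyclohexane-1,3-dione, drawn as the enol (6S)-3,6-dihydroxy-2-octadecanoylcyclohex-2-en-1-one | CCCCCCCCCCCCCCCCCC(=O)C1=C(O)CC[C@H](O)C1=O | target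

**Step count and risks**

Total step count: 3. Longest linear sequence: 3 steps (1 → 4 → 8 → 10).

Steps most likely to fail:

Step 2 (proposed method). The cascade may stall after the epoxide opening, because the malonate C–H of 6 and 7 is deprotonated under the conditions. The Claisen closure then has to compete with intramolecular O-alkylation of the diketonate by the oxirane and with methanolysis of the oxirane. The fallback uses known chemistry, sets out from 1 and returns at 10. Commercial (2S)-5-oxooxolane-2-carboxylic acid, the lactone acid of the L-glutamic acid series, is converted with oxalyl chloride and catalytic DMF into (2S)-5-oxooxolane-2-carbonyl chloride F1. Enolate 3, generated from 1 with LiN(SiMe3)2 in toluene, is C-acylated by F1 to give (5S)-5-(3-oxoicosanoyl)oxolan-2-one F2, which already holds all ring carbons. NaOMe in MeOH–THF then opens the lactone and closes the carbocycle by Dieckmann-type acylation of the diketonate carbon, which should give 10 directly without any decarboxylation. This fallback gives up the one-flask formation of the two ring bonds and forms C2–C3 and C1–C2 in separate steps.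

Step 1. The enolate or the amide base may open the oxirane, proton transfer may erode the regiochemistry of the enolate, and the epoxy diketone may cyclise through its enol oxygen during work-up or on silica. The fallback sets out from 2 and 5 and returns at 7; it reverses the order of the two C–C bond formations so that no epoxy diketone is handled. Sodiomalonate from 5 (NaOMe, MeOH) opens 2 at its CH2 terminus to give 1-tert-butyl 1,3-dimethyl (3S)-3-hydroxypropane-1,1,3-tricarboxylate F3, which lactonises in the flask to 4-tert-butyl 2-methyl (2S)-5-oxooxolane-2,4-dicarboxylate F4. F4 is converted into its lithium enolate (LiN(SiMe3)2, one equivalent), which masks the lactone and the tert-butyl ester. Its remaining methyl ester then acylates enolate 3 (two equivalents, THF, −78 °C) in a crossed Claisen condensation, which should give lactone 7 after acidification. Compound 7 is taken into NaOMe–MeOH as in step 2 to reach 8.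

Step 3. Acidolysis and warming may promote dehydration of the ketol with aromatisation of the ring, or enolisation toward the carbinol carbon with loss of configurational purity. The fallback sets out from 4 and returns at 10. The annulation of step 2 is run with diallyl malonate (NaH, THF, a little allyl alcohol as proton shuttle). It should pass through diallyl 2-[(2S)-2-hydroxy-3,5-dioxodocosyl]propanedioate F5 and prop-2-en-1-yl (5S)-2-oxo-5-(3-oxoicosanoyl)oxolane-3-carboxylate F6 to prop-2-en-1-yl (5S)-5-hydroxy-3-octadecanoyl-2,4-dioxocyclohexane-1-carboxylate F7. The allyl group is then transferred to morpholine with catalytic Pd(PPh3)4 (zerovalent palladium) in THF at room temperature. Keto acid 9, released in this way, should decarboxylate to 10 after mild acidification at or slightly above room temperature, so that no strong acid is needed.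

**Further compounds**

F1 | step 2 | (2S)-5-oxooxolane-2-carbonyl chloride | O=C(Cl)[C@@H]1CCC(=O)O1
F2 | step 2 | (5S)-5-(3-oxoicosanoyl)oxolan-2-one | CCCCCCCCCCCCCCCCCC(=O)CC(=O)[C@@H]1CCC(=O)O1
F3 | step 1 | 1-tert-butyl 1,3-dimethyl (3S)-3-hydroxypropane-1,1,3-tricarboxylate | COC(=O)[C@@H](O)CC(C(=O)OC)C(=O)OC(C)(C)C
F4 | step 1 | 4-tert-butyl 2-methyl (2S)-5-oxooxolane-2,4-dicarboxylate | COC(=O)[C@@H]1CC(C(=O)OC(C)(C)C)C(=O)O1
F5 | step 3 | diallyl 2-[(2S)-2-hydroxy-3,5-dioxodocosyl]propanedioate | CCCCCCCCCCCCCCCCCC(=O)CC(=O)[C@@H](O)CC(C(=O)OCC=C)C(=O)OCC=C
F6 | step 3 | prop-2-en-1-yl (5S)-2-oxo-5-(3-oxoicosanoyl)oxolane-3-carboxylate | CCCCCCCCCCCCCCCCCC(=O)CC(=O)[C@@H]1CC(C(=O)OCC=C)C(=O)O1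
F7 | step 3 | prop-2-en-1-yl (5S)-5-hydroxy-3-octadecanoyl-2,4-dioxocyclohexane-1-carboxylate | CCCCCCCCCCCCCCCCCC(=O)C1=C(O)C(C(=O)OCC=C)C[C@H](O)C1=O
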